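If a product curve slows well short of the charge, as the north run does with 35% at 8.00 h, 55% at 20.0 h and 65% at 40.0 h, one way to read it is that catalyst is being lost while substrate is still there. So the question for these flasks is how much product a catalyst gives before it is lost.

| flask | substrate | coupling partner | free catalyst | remark | time |
|---|---|---|---|---|---|
| west | 20 mM | 1.8 equiv | 0.2 mol% | run made earlier |  |
| south-east | 28 mM | 1.8 equiv | 0.2 mol% | run made earlier |  |
| north | 44 mM | 1.8 equiv | 0.2 mol% | run made earlier |  |
| north-west | 20 mM | 1.8 equiv | 0.1 mol% | run made earlier |  |
| summer | 20 mM | 1.80 equiv (fed, over 1.50 d) | 0.2 mol% | a stirred flask in which coupling partner is dosed at a steady rate over 1.50 d without added volume, worked up at 3.0 d | 3.0 d |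
| dawn | 20 mM (fed, over 1.50 d) | 1.80 equiv | 0.2 mol% | a stirred flask in which substrate is dosed at a steady rate over 1.50 d without added volume, worked up at 3.0 d | 3.0 d |
| autumn | 20 mM | 1.80 equiv | 0.2 mol% | everything together in a closed stirred flask, run for 3.0 d | 3.0 d |
| noon | 20 mM | 1.80 equiv | 0.2 mol% | one stirred flow tank at steady state, fed with the mixture as stated, mean residence time 3.0 d |  |

| run | time / h | product / % |
|---|---|---|
| west | 3.00 | 6 |
| west | 8.00 | 27 |
| west | 20.0 | 41 |
| west | 40.0 | 53 |
| south-east | 10.0 | 30 |
| south-east | 20.0 | 48 |
| south-east | 30.0 | 56 |
| south-east | 40.0 | 57 |
| north | 3.00 | 15 |
| north | 8.00 | 35 |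
| north | 20.0 | 55 |
| north | 40.0 | 65 |
| north-west | 3.00 | 7 |
| north-west | 8.00 | 12 |
| north-west | 20.0 | 24 |
| north-west | 40.0 | 33 |

(scatter of a reading: 2 percentage points)

- the stated concentrations are those of everything mixed, before any reaction; amounts are the same in each set-up
- the feed brings no volume worth counting
- the earlier runs were made in a closed, stirred flask

* order of the set-ups by the amount of product at the outlet or at the end, in percent of the substrate put in, highest first (summer / dawn / autumn / noon)
* amount of product at the outlet or at the end, in percent of the substrate put in, summer
* amount of product at the outlet or at the end, in percent of the substrate put in, dawn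
* amount of product at the outlet or at the end, in percent of the substrate put in, autumn
* amount of product at the outlet or at the end, in percent of the substrate put in, noon

Two chemists read these runs differently. The first holds that the catalyst dies on a clock, the same share each hour, whatever the flask contains. Her evidence is that at 40.0 h the logarithm of the substrate fraction left in west is twice that in north-west, which has half the catalyst, so the rate follows the catalyst.

The second, whose side I take, points out that north at 20.0 h has 55% and west at 40.0 h has 53%, within the scatter, although north's charge is 2.20 times west's. Hours therefore shrink as the charge rises, so I read both making and loss as speeding up with concentration, which makes the catalyst's account depend on the mix and not on its strength.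

North at 40.0 h has made 325 moles of product per mole of catalyst charged. That is a floor for N, the moles of product made per mole of catalyst lost (a turnover number), if some catalyst still lives. These runs all hold the equivalents fixed, so blaming the coupling partner for the loss is my choice: I take N as proportional to substrate over partner.

My reckoning follows from that. Autumn lies on north's curve at 32.7 h, which gives 61.4%. Taking the dosed reagent at half its charged level, dawn's N falls by a factor of 2, and its yield with it, giving 30.7%. Summer's N rises by the same factor, which pays for 130% of the charge, so I put summer above autumn and autumn above dawn; this reckoning gives noon no figure.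

The forecast gives 46% for summer, 43% for dawn, 60% for autumn and 41% for noon, in the order autumn > summer > dawn > noon, on the clock view: “Dosing wastes early catalyst life”.

The flasks give 74.2% for summer, 34.0% for dawn, 66.2% for autumn and 46.9% for noon, in the order summer > autumn > noon > dawn.

    coupling partner + catalyst intermediate A → spent catalyst (k = 1.80 L mol⁻¹ h⁻¹)
    coupling partner + free catalyst ⇌ catalyst intermediate A (K = 330 L mol⁻¹, k = 3100 L mol⁻¹ h⁻¹)
    catalyst intermediate B ⇌ free catalyst + product (K = 0.0130 M, k = 77.0 h⁻¹)
    substrate + catalyst intermediate A ⇌ catalyst intermediate B (K = 710 L mol⁻¹, k = 1700 L mol⁻¹ h⁻¹)

At 1.02 d in summer, catalyst intermediate A goes forward to catalyst intermediate B 700 times as fast as it is lost with coupling partner to spent catalyst, forward rate alone, and 230 times at 3.00 d. With 85.6% spent, autumn's N is 387, above the floor of 325, and summer's, with 71.0% spent, is 522. The clock view has its region in a closed flask such as autumn, where coupling partner still stands at 63.0% of its charge at 3.00 d and the loss is roughly pseudo-first-order. The neighbour of summer charged with 0.08 mol% catalyst gives 40.1% with 78.0% spent, an N of 643.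

Readings and results are simulated for an exercise.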